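**Retrosynthetic overview**
1. Lactone C=O: the last step oxidises C2 of an isoflavylium / 2-hydroxyisoflav-3-ene, as in the isoflavene → 3-arylcoumarin step of the pathway.
2. Ring C: the isoflavylium comes from a ring-opened 2-hydroxyisoflavanone equivalent (a β-keto acetal) by C4 reduction and acid collapse (O1–C2 closure, dehydration), without passing through the isoflavone.
3. C3–aryl bond: the keto acetal comes from a 2'-hydroxychalcone by an isoflavone-synthase-type oxidative 1,2-aryl shift.
4. Chalcone: Claisen–Schmidt union of a ring A acetophenone with a ring B/D chroman aldehyde.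
5. Ring D: C3-prenylation of 2,4-dihydroxybenzaldehyde, then acid cyclisation onto the 4-OH. Ring D is formed first and ring C last; rings A and B are bought.

Assumption: the target has no stereocentre and no stereogenic double bond, so it is achiral and there is no enantiomer to select. The transient stereocentres in three intermediates form as racemates or mixtures and are erased later.

**Step 1**
Reactants: 1 2,4-dihydroxybenzaldehyde; 2 prenyl bromide (1-bromo-3-methylbut-2-ene)
Product: 4 5-hydroxy-2,2-dimethylchroman-6-carbaldehyde, via 3-prenyl-2,4-dihydroxybenzaldehyde 3 (not isolated)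
Conditions: KOH (1.1 equiv), H2O, 0 °C to rt; dil. HCl, take up in toluene; TsOH·H2O (10 mol %), 80 °C (crude, telescoped)
Reagents that add atoms: none
Why: In water the phenoxide of 1 is C-alkylated at C3, the carbon activated by both oxygens (phenoxide C-alkylation as a biomimetic aromatic prenylation), and TsOH then protonates the prenyl alkene to the tertiary cation, which the free 4-OH captures rather than the aldehyde-chelated 2-OH (Markovnikov intramolecular hydroalkoxylation), closing ring D with no stereocentre formed.

**Step 2**
Reactants: 4 5-hydroxy-2,2-dimethylchroman-6-carbaldehyde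
Product: 5 5-methoxy-2,2-dimethylchroman-6-carbaldehyde
Conditions: MeI (1.5 equiv), K2CO3, DMF, rt to 40 °C
Reagents that add atoms: methyl iodide, CI
Why: Ring D closure has already tied up the 4-OH, so a Williamson ether synthesis can only methylate the one remaining phenol, and the aldehyde is inert.

**Step 3**
Reactants: 6 2,4-dihydroxy-6-methoxyacetophenone
Product: 7 1-[2-hydroxy-6-methoxy-4-(methoxymethoxy)phenyl]ethanone
Conditions: MOMCl (1.05 equiv), K2CO3, acetone, 0 °C to rt
Reagents that add atoms: chloromethyl methyl ether, COCCl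
Why: The 4-OH is more acidic and is not hydrogen-bonded, so it is alkylated selectively (Williamson-type acetal protection) while the ketone-chelated 2-OH stays free to become O1.

**Step 4**
Reactants: 5 5-methoxy-2,2-dimethylchroman-6-carbaldehyde; 7 1-[2-hydroxy-6-methoxy-4-(methoxymethoxy)phenyl]ethanone
Product: 8 (E)-1-[2-hydroxy-6-methoxy-4-(methoxymethoxy)phenyl]-3-(5-methoxy-2,2-dimethylchroman-6-yl)prop-2-en-1-one
Conditions: KOH (50 % aq.), EtOH, rt, 36 h; cold AcOH to pH 5–6
Reagents that add atoms: none
Why: In this Claisen–Schmidt condensation the methyl ketone enolate adds to the non-enolisable aldehyde and E1cB dehydration gives the thermodynamic E-enone, with the MOM ether and ring D stable to base.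

**Step 5**
Reactants: 8 the (E)-2'-hydroxychalcone
Product: 9 (±)-1-[2-hydroxy-6-methoxy-4-(methoxymethoxy)phenyl]-3,3-dimethoxy-2-(5-methoxy-2,2-dimethylchroman-6-yl)propan-1-one
Conditions: Tl(NO3)3·3H2O (1.1 equiv), MeOH, 0 °C to rt, 1–2 h; filter TlNO3, NaHCO3 wash
Reagents that add atoms: methanol, CO
Why: Trivalent thallium adds to Cα and methanol to Cβ of the enone, and loss of monovalent thallium drives the very electron-rich 2,4-dialkoxyaryl ring from Cβ to Cα through a phenonium ion (McKillop–Taylor oxidative rearrangement of chalcones, the laboratory counterpart of isoflavone synthase), leaving Cβ as the dimethyl acetal and a racemic C3 centre that is erased in step 6.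

**Step 6**
Reactants: 9 the β-keto acetal
Product: 11 7-hydroxy-5-methoxy-3-(5-methoxy-2,2-dimethylchroman-6-yl)chromenylium chloride, via hydroxy acetal 10 (not isolated)
Conditions: NaBH4 (4 equiv), THF/MeOH, 0 to 40 °C; then 3 M HCl in MeOH, 50 °C, 1 h; concentrate, precipitate with Et2O
Reagents that add atoms: hydrogen chloride, Cl
Why: Proposed new method: hydride reduces the C4 ketone of this ring-opened 2-hydroxyisoflavanone equivalent (the carbinol forms as an inconsequential diastereomer mixture), then methanolic HCl ionises the acetal so that the free ortho-phenol closes ring C at C2 (the same O1–C2 bond the plant makes in the chalcone-to-flavanone cyclisation), the ortho/para-trioxygenated benzylic C4–OH leaves by E1 dehydration, the MOM ether is methanolysed, and loss of the last methoxy group gives the aromatic benzopyrylium sink that erases both stereocentres; the closest known reaction types are the acid closure of the same keto acetals to isoflavones, the NaBH4/acid conversion of 2'-hydroxychalcones into flav-3-enes and the acid ionisation of 2-alkoxy-2H-chromenes to benzopyrylium salts.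

**Step 7**
Reactants: 11 the isoflavylium chloride
Product: 13 7-hydroxy-5-methoxy-3-(5-methoxy-2,2-dimethylchroman-6-yl)coumarin, via isoflavene lactol 12 (not isolated)
Conditions: NaOAc (1.2 equiv), dioxane/H2O 10:1, rt, 10 min; DDQ (1.05 equiv), 0 °C to rt
Reagents that add atoms: water, O
Why: Proposed new method: the buffer turns the cation into its C2 pseudobase 12 (a racemic lactol, formed at C2 because that position is open while C4 is shielded by the 5-OMe and the 3-aryl group), whose C2–H lies between two oxygens and is vinylogously activated by the free para 7-OH, so DDQ removes it as hydride and the protonated lactone simply loses a proton, mirroring the biosynthetic isoflavene-to-arylcoumarin oxidation and removing the last stereocentre; the closest known reaction types are the DDQ oxidation of pterocarp-6a-enes to coumestans and of unprotected p-hydroxycinnamyl alcohols to cinnamaldehydes.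

**Compound list**
1 | 2,4-dihydroxybenzaldehyde | O=Cc1ccc(O)cc1O | starting material
2 | prenyl bromide (1-bromo-3-methylbut-2-ene) | CC(C)=CCBr | starting material
3 | 2,4-dihydroxy-3-(3-methylbut-2-en-1-yl)benzaldehyde | CC(C)=CCc1c(O)ccc(C=O)c1O | intermediate
4 | 5-hydroxy-2,2-dimethylchroman-6-carbaldehyde | CC1(C)CCc2c(O1)ccc(C=O)c2O | intermediate
5 | 5-methoxy-2,2-dimethylchroman-6-carbaldehyde | COc1c(C=O)ccc2OC(C)(C)CCc12 | intermediate
6 | 2,4-dihydroxy-6-methoxyacetophenone | CC(=O)c1c(O)cc(O)cc1OC | starting material
7 | 1-[2-hydroxy-6-methoxy-4-(methoxymethoxy)phenyl]ethanone | CC(=O)c1c(O)cc(OCOC)cc1OC | intermediate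
8 | (E)-1-[2-hydroxy-6-methoxy-4-(methoxymethoxy)phenyl]-3-(5-methoxy-2,2-dimethylchroman-6-yl)prop-2-en-1-one | COCOc1cc(O)c(C(=O)/C=C/c2ccc3OC(C)(C)CCc3c2OC)c(OC)c1 | intermediate
9 | (±)-1-[2-hydroxy-6-methoxy-4-(methoxymethoxy)phenyl]-3,3-dimethoxy-2-(5-methoxy-2,2-dimethylchroman-6-yl)propan-1-one (racemic) | COCOc1cc(O)c(C(=O)C(C(OC)OC)c2ccc3OC(C)(C)CCc3c2OC)c(OC)c1 | intermediate
10 | 1-[2-hydroxy-6-methoxy-4-(methoxymethoxy)phenyl]-3,3-dimethoxy-2-(5-methoxy-2,2-dimethylchroman-6-yl)propan-1-ol (racemic diastereomer mixture) | COCOc1cc(O)c(C(O)C(C(OC)OC)c2ccc3OC(C)(C)CCc3c2OC)c(OC)c1 | intermediate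
11 | 7-hydroxy-5-methoxy-3-(5-methoxy-2,2-dimethylchroman-6-yl)chromenylium chloride | COc1cc(O)cc2[o+]cc(-c3ccc4OC(C)(C)CCc4c3OC)cc12.[Cl-] | intermediate
12 | 5-methoxy-3-(5-methoxy-2,2-dimethylchroman-6-yl)-2H-chromene-2,7-diol (racemic) | COc1cc(O)cc2OC(O)C(=Cc12)c1ccc2OC(C)(C)CCc2c1OC | intermediate
13 | 7-hydroxy-5-methoxy-3-(5-methoxy-2,2-dimethylchroman-6-yl)-2H-chromen-2-one (CNP0139207.0, achiral) | COc1c(-c2cc3c(OC)cc(O)cc3oc2=O)ccc2c1CCC(C)(C)O2 | target

**Total step count:** 7. **Longest linear sequence:** 6 (steps 1, 2, 4, 5, 6, 7).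

**Three steps most likely to fail**

Step 7 (DDQ oxidation of the pseudobase with the phenol free). The risks are competing hydration at C4, which would lead to the isoflavone, and attack of the oxidant on the free phenol or on the benzylic CH2 of ring D. The fallback sets out from 11 and replaces hydride abstraction by an aldehyde-to-acid oxidation followed by lactonisation. Aqueous NaOH under nitrogen takes 11 through 12 to its ring-opened form, (Z)-3-(2,4-dihydroxy-6-methoxyphenyl)-2-(5-methoxy-2,2-dimethylchroman-6-yl)acrylaldehyde F5. Ag2O in the same alkaline medium then oxidises the aldehyde to (Z)-3-(2,4-dihydroxy-6-methoxyphenyl)-2-(5-methoxy-2,2-dimethylchroman-6-yl)acrylic acid F6. Acidifying and warming with catalytic HCl lactonises F6, which also drains any E isomer through the acid-mediated equilibrium. The fallback comes back to the route at 13.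

Step 6 (reduction and acid collapse). The risks are slow reduction of the chelated, very electron-rich ketone, over-reduction through an ortho-quinone methide, and premature closure to the isoflavone. The fallback sets out from 9 and follows the full biosynthetic order through the isoflavone.
- Refluxing HCl/MeOH closes ring C and removes the MOM group, giving 7-hydroxy-5-methoxy-3-(5-methoxy-2,2-dimethylchroman-6-yl)-4H-chromen-4-one F2.
- H2 over Pd/C in EtOH reduces F2 to 5-methoxy-3-(5-methoxy-2,2-dimethylchroman-6-yl)chroman-4,7-diol F3.
- TsOH·H2O in warm toluene dehydrates F3 to 5-methoxy-3-(5-methoxy-2,2-dimethylchroman-6-yl)-2H-chromen-7-ol F4.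
- DDQ (2.1 equiv) in wet dioxane takes the C2 methylene of F4 through 12 to the lactone.

The fallback comes back to the route at 13.

Step 1 (C3-selective prenylation). The risks are O-prenylation, C5-prenylation and double alkylation, which typically hold the yield to a moderate level. The fallback sets out from 1 and changes the ring D construction to an aldehyde condensation with electrocyclisation. Treating 1 with 3-methylbut-2-enal and Ca(OH)2 in MeOH at rt gives, by aldol-type attack at C3, dehydration to the ortho-quinone methide and oxa-6π closure, only the angular 5-hydroxy-2,2-dimethyl-2H-chromene-6-carbaldehyde F1. Hydrogenating the chromene C=C (H2 at 1 atm, Pd/C, EtOAc, stopped after one equivalent) comes back to the route at 4.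

**Further compounds**
F1 | step 1 | 5-hydroxy-2,2-dimethyl-2H-chromene-6-carbaldehyde | CC1(C)C=Cc2c(O1)ccc(C=O)c2O
F2 | step 6 | 7-hydroxy-5-methoxy-3-(5-methoxy-2,2-dimethylchroman-6-yl)-4H-chromen-4-one | COc1cc(O)cc2occ(-c3ccc4OC(C)(C)CCc4c3OC)c(=O)c12
F3 | step 6 | 5-methoxy-3-(5-methoxy-2,2-dimethylchroman-6-yl)chroman-4,7-diol (racemic diastereomer mixture) | COc1cc(O)cc2OCC(C(O)c12)c1ccc2OC(C)(C)CCc2c1OC
F4 | step 6 | 5-methoxy-3-(5-methoxy-2,2-dimethylchroman-6-yl)-2H-chromen-7-ol | COc1cc(O)cc2OCC(=Cc12)c1ccc2OC(C)(C)CCc2c1OC
F5 | step 7 | (Z)-3-(2,4-dihydroxy-6-methoxyphenyl)-2-(5-methoxy-2,2-dimethylchroman-6-yl)acrylaldehyde | O=C/C(=C\c1c(O)cc(O)cc1OC)c1ccc2OC(C)(C)CCc2c1OC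
F6 | step 7 | (Z)-3-(2,4-dihydroxy-6-methoxyphenyl)-2-(5-methoxy-2,2-dimethylchroman-6-yl)acrylic acid | OC(=O)/C(=C\c1c(O)cc(O)cc1OC)c1ccc2OC(C)(C)CCc2c1OC
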